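**Retrosynthetic overview**
- The target is opened at the (E)-alkene between the quaternary ring carbon and the second coumarin: an α-quaternary cyclohexene carbaldehyde plus a (coumarin-3-yl)methyl phosphonium ylide (Wittig), with phenol desilylation last.
- The cyclohexene carbaldehyde comes from an endo-selective, catalyst-controlled Diels–Alder reaction of a 3-(3-methylbuta-1,3-dienyl)coumarin with methacrolein; this sets both stereocentres.
- The dienyl coumarin comes from the same phosphonium salt and methacrolein (Wittig).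
- Key disconnection: the lactone C(acyl)–O(aryl) bond of the phosphonium salt, made by O-acryloylation of a salicylaldehyde and closed by a phosphine-triggered annulation (new step); every coumarin ring of the target comes from this step.
- Ring order: coumarin pyranone ring (made once, used twice), then the cyclohexene ring, then attachment of the second coumarin.

Assumption: 2,4-dihydroxy-3-methoxybenzaldehyde 1 is bought as a catalogue building block; the sense of induction in step 4 is taken from the accepted transition-state model of the catalyst and is to be confirmed by chiroptical comparison with the target (the antipodal catalyst is equally available).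

**Step 1**
Reactants: 1 2,4-dihydroxy-3-methoxybenzaldehyde; 2 chlorotriisopropylsilane
Product: 3 2-hydroxy-3-methoxy-4-[(triisopropylsilyl)oxy]benzaldehyde
Conditions: 2 (1.05 equiv), imidazole (1.2 equiv), CH2Cl2, 0 °C → rt
Reagents that add atoms: chlorotriisopropylsilane, CC(C)[Si](Cl)(C(C)C)C(C)C
Why: Selective phenol silylation (silyl ether formation) at the 4-OH, because the 2-OH is hydrogen-bonded to the formyl group and flanked on both sides; the silyl ether keeps the later 7-OH away from the bases and the Lewis acid of steps 2–5, and no stereocentre is formed.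

**Step 2**
Reactants: 3 2-hydroxy-3-methoxy-4-[(triisopropylsilyl)oxy]benzaldehyde; 4 acryloyl chloride; 5 tributylphosphine
Product: 8 tributyl({8-methoxy-2-oxo-7-[(triisopropylsilyl)oxy]-2H-chromen-3-yl}methyl)phosphonium chloride, via aryl acrylate 6 (not isolated), via hydroxylactone phosphonium chloride 7 (not isolated)
Conditions: 4 (1.05 equiv), Et3N (1.1 equiv), CH2Cl2, 0 °C, 1 h; then PBu3 (1.05 equiv), 0 → 40 °C
Reagents that add atoms: acryloyl chloride, C=CC(=O)Cl; tributylphosphine, CCCCP(CCCC)CCCC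
Why: Proposed new method: O-acryloylation forms the lactone C(acyl)–O(aryl) bond, then PBu3 adds to the aryl acrylate (phospha-Michael), the zwitterionic enolate closes onto the ortho-formyl group (6-enolendo-exo-trig, intramolecular Morita–Baylis–Hillman-type aldol) to give 7, and Et3N-mediated E1cB dehydration, driven by aromatisation to the coumarin and with Et3NH+Cl− as proton and chloride source, retains the phosphine as the allylic phosphonium salt 8 instead of releasing it (net 3 + 4 + 5 → 8 + H2O, Et3N returned); the closest known reaction types are the amine- or phosphine-mediated intramolecular Morita–Baylis–Hillman cyclisation and the SN2′ phosphination of Morita–Baylis–Hillman adducts to allylic phosphonium salts; no stereocentre is carried into 8.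

**Step 3**
Reactants: 8 tributyl({8-methoxy-2-oxo-7-[(triisopropylsilyl)oxy]-2H-chromen-3-yl}methyl)phosphonium chloride; 9 methacrolein
Product: 10 8-methoxy-3-[(1E)-3-methylbuta-1,3-dien-1-yl]-7-[(triisopropylsilyl)oxy]-2H-chromen-2-one
Conditions: KN(SiMe3)2 (1.05 equiv), THF, −78 °C; then 9 (1.5 equiv), −78 °C → rt; product kept cold in solution and used promptly
Reagents that add atoms: methacrolein, CC(=C)C=O
Why: Wittig olefination with a semi-stabilised allylic tributylphosphonium ylide, a class that gives (E)-alkenes with aldehydes and adds 1,2 to enals; no stereocentre is formed, and 10 is kept cold because it can dimerise thermally.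

**Step 4**
Reactants: 10 8-methoxy-3-[(1E)-3-methylbuta-1,3-dien-1-yl]-7-[(triisopropylsilyl)oxy]-2H-chromen-2-one; 9 methacrolein
Product: 11 (1S,2R)-2-{8-methoxy-2-oxo-7-[(triisopropylsilyl)oxy]-2H-chromen-3-yl}-1,4-dimethylcyclohex-3-ene-1-carbaldehyde
Conditions: (S)-3,3-diphenyl-1-(2-methylphenyl)tetrahydro-1H,3H-pyrrolo[1,2-c][1,3,2]oxazaborole (20 mol %), HN(SO2CF3)2 (18 mol %), 9 (5 equiv), CH2Cl2, −78 → −40 °C
Reagents that add atoms: methacrolein, CC(=C)C=O
Why: Catalytic enantioselective Diels–Alder reaction with a chiral oxazaborolidinium Lewis acid, a class established for 2-methylacrolein with acyclic dienes: the 1-aryl ("ortho") and 3-methyl ("para") effects of the diene agree on one regioisomer, endo placement of the complexed formyl group puts CHO cis to the coumarinyl group, and the catalyst (boron-bound s-trans enal held by a formyl C–H···O contact, one face covered by a phenyl group) directs the diene to the face that gives (1S) at the quaternary carbon and hence (2R) at the methine; the quaternary centre has no α-hydrogen and cannot epimerise later.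

**Step 5**
Reactants: 11 (1S,2R)-2-{8-methoxy-2-oxo-7-[(triisopropylsilyl)oxy]-2H-chromen-3-yl}-1,4-dimethylcyclohex-3-ene-1-carbaldehyde; 8 tributyl({8-methoxy-2-oxo-7-[(triisopropylsilyl)oxy]-2H-chromen-3-yl}methyl)phosphonium chloride
Product: 13 7-hydroxy-3-[(1R,6R)-6-[(E)-2-(7-hydroxy-8-methoxy-2-oxo-2H-chromen-3-yl)ethenyl]-3,6-dimethylcyclohex-2-en-1-yl]-8-methoxy-2H-chromen-2-one (CNP0264408.1), via bis-silyl ether 12 (not isolated)
Conditions: 8 (1.6 equiv), KN(SiMe3)2 (1.5 equiv), THF, −78 °C; then 11, −78 → 50 °C; then AcOH (4 equiv), Bu4NF (3 equiv), THF, 0 °C → rt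
Reagents that add atoms: tributyl({8-methoxy-2-oxo-7-[(triisopropylsilyl)oxy]-2H-chromen-3-yl}methyl)phosphonium chloride, CCCC[P+](CCCC)(CCCC)Cc1cc2ccc(O[Si](C(C)C)(C(C)C)C(C)C)c(OC)c2oc1=O.[Cl-]
Why: A second Wittig (E)-olefination with the same ylide on a non-enolisable aldehyde leaves both stereocentres untouched (the ring descriptors change from 1S,2R to 1R,6R only through CIP priorities and numbering), and acetic-acid-buffered fluoride then cleaves the two aryl silyl ethers without opening the lactones.

**Compound list**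
1 | 2,4-dihydroxy-3-methoxybenzaldehyde | O=Cc1ccc(O)c(OC)c1O | starting material
2 | chlorotriisopropylsilane | CC(C)[Si](Cl)(C(C)C)C(C)C | starting material
3 | 2-hydroxy-3-methoxy-4-[(triisopropylsilyl)oxy]benzaldehyde | O=Cc1ccc(O[Si](C(C)C)(C(C)C)C(C)C)c(OC)c1O | intermediate
4 | acryloyl chloride | C=CC(=O)Cl | starting material
5 | tributylphosphine | CCCCP(CCCC)CCCC | starting material
6 | 2-formyl-6-methoxy-5-[(triisopropylsilyl)oxy]phenyl prop-2-enoate | C=CC(=O)Oc1c(C=O)ccc(O[Si](C(C)C)(C(C)C)C(C)C)c1OC | intermediate (not isolated)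
7 | tributyl({4-hydroxy-8-methoxy-2-oxo-7-[(triisopropylsilyl)oxy]-3,4-dihydro-2H-chromen-3-yl}methyl)phosphonium chloride (diastereomer mixture) | CCCC[P+](CCCC)(CCCC)CC1C(O)c2ccc(O[Si](C(C)C)(C(C)C)C(C)C)c(OC)c2OC1=O.[Cl-] | intermediate (not isolated)
8 | tributyl({8-methoxy-2-oxo-7-[(triisopropylsilyl)oxy]-2H-chromen-3-yl}methyl)phosphonium chloride | CCCC[P+](CCCC)(CCCC)Cc1cc2ccc(O[Si](C(C)C)(C(C)C)C(C)C)c(OC)c2oc1=O.[Cl-] | intermediate
9 | methacrolein (2-methylprop-2-enal) | CC(=C)C=O | starting material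
10 | 8-methoxy-3-[(1E)-3-methylbuta-1,3-dien-1-yl]-7-[(triisopropylsilyl)oxy]-2H-chromen-2-one | CC(=C)/C=C/c1cc2ccc(O[Si](C(C)C)(C(C)C)C(C)C)c(OC)c2oc1=O | intermediate
11 | (1S,2R)-2-{8-methoxy-2-oxo-7-[(triisopropylsilyl)oxy]-2H-chromen-3-yl}-1,4-dimethylcyclohex-3-ene-1-carbaldehyde | O=C[C@@]1(C)CCC(C)=C[C@H]1c3cc2ccc(O[Si](C(C)C)(C(C)C)C(C)C)c(OC)c2oc3=O | intermediate
12 | 3-[(1R,6R)-3,6-dimethyl-6-[(E)-2-{8-methoxy-2-oxo-7-[(triisopropylsilyl)oxy]-2H-chromen-3-yl}ethenyl]cyclohex-2-en-1-yl]-8-methoxy-7-[(triisopropylsilyl)oxy]-2H-chromen-2-one | COc1c(O[Si](C(C)C)(C(C)C)C(C)C)ccc2cc(/C=C/[C@@]3(C)CCC(C)=C[C@H]3c3cc4ccc(O[Si](C(C)C)(C(C)C)C(C)C)c(OC)c4oc3=O)c(=O)oc12 | intermediate (not isolated)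
13 | 7-hydroxy-3-[(1R,6R)-6-[(E)-2-(7-hydroxy-8-methoxy-2-oxo-2H-chromen-3-yl)ethenyl]-3,6-dimethylcyclohex-2-en-1-yl]-8-methoxy-2H-chromen-2-one | COc1c(O)ccc2cc(/C=C/[C@@]3(C)CCC(C)=C[C@H]3c3cc4ccc(O)c(OC)c4oc3=O)c(=O)oc12 | target

**Total step count:** 5
**Longest linear sequence:** 5 (1 → 3 → 8 → 10 → 11 → 13; salt 8 is used in steps 3 and 5)

**Three steps most likely to fail**

Step 2 (the proposed new step). Risks are oligomerisation of the aryl acrylate and incomplete dehydration. The fallback uses known chemistry; it sets out from 3 and comes back to the route at 10. Compound 3 is heated with commercial ethyl 2-(triphenylphosphoranylidene)propanoate in N,N-diethylaniline at 200 °C (Wittig olefination, thermal isomerisation and lactonisation) to give 8-methoxy-3-methyl-7-[(triisopropylsilyl)oxy]-2H-chromen-2-one F1. Wohl–Ziegler bromination (N-bromosuccinimide, AIBN, PhCF3, 80 °C) gives 3-(bromomethyl)-8-methoxy-7-[(triisopropylsilyl)oxy]-2H-chromen-2-one F2. PBu3 in toluene converts this into tributyl({8-methoxy-2-oxo-7-[(triisopropylsilyl)oxy]-2H-chromen-3-yl}methyl)phosphonium bromide F3. F3 is used in place of 8 under the conditions of step 3 to reach 10, and again in step 5.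

Step 4. Risks are sequestration of the boron catalyst by the Lewis-basic coumarin carbonyl and an insufficient endo preference or enantiomeric excess. The fallback sets out from 10 and comes back at 12. Diene 10 is heated in toluene at 110 °C so that it undergoes the uncatalysed endo Diels–Alder homodimerisation, the isopropenyl group of a second molecule acting as dienophile; this gives racemic 12 directly. Preparative chromatography on a chiral phase (SFC) removes ent-12 F4 and delivers 12, which is desilylated as in the second stage of step 5.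

Step 5. The risk is slow addition of the bulky semi-stabilised ylide to the α-quaternary aldehyde. The fallback sets out from 11 and comes back at 12; it builds the second coumarin on the core by acylation and ring closure instead of bringing it in preformed. Aldehyde 11 is homologated with the small non-stabilised ylide from commercial (2-carboxyethyl)triphenylphosphonium bromide and NaN(SiMe3)2 to give (3Z)-4-[(1R,2R)-2-{8-methoxy-2-oxo-7-[(triisopropylsilyl)oxy]-2H-chromen-3-yl}-1,4-dimethylcyclohex-3-en-1-yl]but-3-enoic acid F5. Esterification with 3 (N,N'-dicyclohexylcarbodiimide, 4-(dimethylamino)pyridine, CH2Cl2) gives the 2-formylaryl ester F6. Treatment with 1,8-diazabicyclo[5.4.0]undec-7-ene closes F6 by intramolecular Knoevenagel condensation to the (Z)-isomer of 12 F7. I2 (5 mol %) in toluene under visible light then equilibrates the disubstituted alkene to the (E)-isomer 12, which is desilylated as in step 5.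

**Further compounds**
F1 | step 2 | 8-methoxy-3-methyl-7-[(triisopropylsilyl)oxy]-2H-chromen-2-one | Cc1cc2ccc(O[Si](C(C)C)(C(C)C)C(C)C)c(OC)c2oc1=O
F2 | step 2 | 3-(bromomethyl)-8-methoxy-7-[(triisopropylsilyl)oxy]-2H-chromen-2-one | BrCc1cc2ccc(O[Si](C(C)C)(C(C)C)C(C)C)c(OC)c2oc1=O
F3 | step 2 | tributyl({8-methoxy-2-oxo-7-[(triisopropylsilyl)oxy]-2H-chromen-3-yl}methyl)phosphonium bromide | CCCC[P+](CCCC)(CCCC)Cc1cc2ccc(O[Si](C(C)C)(C(C)C)C(C)C)c(OC)c2oc1=O.[Br-]
F4 | step 4 | ent-12, the (1S,6S)-enantiomer of 12 | COc1c(O[Si](C(C)C)(C(C)C)C(C)C)ccc2cc(/C=C/[C@]3(C)CCC(C)=C[C@@H]3c3cc4ccc(O[Si](C(C)C)(C(C)C)C(C)C)c(OC)c4oc3=O)c(=O)oc12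
F5 | step 5 | (3Z)-4-[(1R,2R)-2-{8-methoxy-2-oxo-7-[(triisopropylsilyl)oxy]-2H-chromen-3-yl}-1,4-dimethylcyclohex-3-en-1-yl]but-3-enoic acid | OC(=O)C/C=C\[C@@]1(C)CCC(C)=C[C@H]1c3cc2ccc(O[Si](C(C)C)(C(C)C)C(C)C)c(OC)c2oc3=O
F6 | step 5 | 2-formyl-6-methoxy-5-[(triisopropylsilyl)oxy]phenyl (3Z)-4-[(1R,2R)-2-{8-methoxy-2-oxo-7-[(triisopropylsilyl)oxy]-2H-chromen-3-yl}-1,4-dimethylcyclohex-3-en-1-yl]but-3-enoate | O=Cc1ccc(O[Si](C(C)C)(C(C)C)C(C)C)c(OC)c1OC(=O)C/C=C\[C@@]1(C)CCC(C)=C[C@H]1c3cc2ccc(O[Si](C(C)C)(C(C)C)C(C)C)c(OC)c2oc3=O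
F7 | step 5 | (Z)-isomer of 12, 3-[(1R,6R)-3,6-dimethyl-6-[(Z)-2-{8-methoxy-2-oxo-7-[(triisopropylsilyl)oxy]-2H-chromen-3-yl}ethenyl]cyclohex-2-en-1-yl]-8-methoxy-7-[(triisopropylsilyl)oxy]-2H-chromen-2-one | COc1c(O[Si](C(C)C)(C(C)C)C(C)C)ccc2cc(/C=C\[C@@]3(C)CCC(C)=C[C@H]3c3cc4ccc(O[Si](C(C)C)(C(C)C)C(C)C)c(OC)c4oc3=O)c(=O)oc12
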